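The route rests on disconnecting the side chain between the allylic carbinol carbon C-3' and the methylene C-4' (hept-1-en-2-yl chain numbered C-1' to C-7', ring as 7-oxabicyclo[4.1.0]heptane), an aldol bond once the angeloyloxy carbon C-5' is taken to the ketone level. A reagent-controlled boron aldol unites the fully functionalised 2-(7-oxabicyclo[4.1.0]heptan-4-yl)acrolein, made from (R)-carvone, with 3-methyl-3-(triethylsilyloxy)butan-2-one, forming the C-3'–C-4' bond and the (3'R)-carbinol in one operation. It exploits the 1,3-dioxygenation at C-3'/C-5' beside the exocyclic C-2'=C-1' alkene on ring carbon C-4: the ketone can enolise only at its methyl group and the enal not at all. Catalyst-controlled reduction then sets the anti C-5' centre before angeloylation.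

Key step: step 9

Remark: angelic acid [(Z)-2-methylbut-2-enoic acid], 2,4,6-trichlorobenzoyl chloride, (−)-Ipc2BCl (the reagent made from (+)-α-pinene) and the oxazaborolidine catalyst are taken as purchased reagents.

Step 1
Reactants: 1 (R)-(−)-carvone
Product: 3 (5S,6S)-6-hydroxy-2-methyl-5-(prop-1-en-2-yl)cyclohex-2-en-1-one (hydroxyl trans to isopropenyl), via lithium dienolate 2 (not isolated)
Conditions: LiN(i-Pr)2, THF, −78 °C; then 3-phenyl-2-(phenylsulfonyl)oxaziridine, −78 °C; aq. NH4Cl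
Reagents that add atoms: 3-phenyl-2-(phenylsulfonyl)oxaziridine, O=S(=O)(c1ccccc1)N1OC1c1ccccc1
Why: Kinetic deprotonation of the cross-conjugated enone at C-6 should give dienolate 2, and its hydroxylation by the N-sulfonyloxaziridine (Davis enolate oxidation) is expected on the face opposite the adjacent C-5 isopropenyl group, giving the trans ketol.

Step 2
Reactants: 3 trans ketol
Product: 4 (1R,6S)-3-methyl-2-oxo-6-(prop-1-en-2-yl)cyclohex-3-en-1-yl acetate (acetoxy cis to isopropenyl)
Conditions: PPh3, DIAD, AcOH, THF, 0 °C → rt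
Reagents that add atoms: acetic acid, CC(=O)O
Why: Mitsunobu reaction in which acetate displaces the oxyphosphonium group at the SN2-activated α-keto carbon with inversion, placing the acetoxy group cis to the isopropenyl group.

Step 3
Reactants: 4 cis acetoxy enone
Product: 5 (1R,2S,6S)-2-hydroxy-3-methyl-6-(prop-1-en-2-yl)cyclohex-3-en-1-yl acetate (all-cis)
Conditions: NaBH4, CeCl3·7H2O, MeOH, −78 °C
Reagents that add atoms: none
Why: Luche reduction gives 1,2-reduction only, and in the preferred half-chair (isopropenyl equatorial, acetoxy axial) hydride should add axially on the face anti to the axial C–O bond, the same face as in the carvone to cis-carveol reduction, so the new carbinol is cis to both neighbours.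

Step 4
Reactants: 5 all-cis allylic alcohol
Product: 6 (1R,2R,3R,4S,6S)-2-hydroxy-1-methyl-4-(prop-1-en-2-yl)-7-oxabicyclo[4.1.0]heptan-3-yl acetate
Conditions: VO(acac)2 (cat.), t-BuOOH, CH2Cl2, 0 °C → rt
Reagents that add atoms: tert-butyl hydroperoxide, CC(C)(C)OO
Why: Vanadium-catalysed hydroxyl-directed epoxidation, in which the bound allylic alkoxide delivers oxygen to the ring alkene on its own face, sets both epoxide carbons syn to the hydroxyl and leaves the undirected isopropenyl alkene untouched.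

Step 5
Reactants: 6 epoxy alcohol
Product: 7 (1S,2R,3R,4S,6S)-3-acetoxy-1-methyl-4-(prop-1-en-2-yl)-7-oxabicyclo[4.1.0]heptan-2-yl (Z)-2-methylbut-2-enoate
Conditions: angelic acid, 2,4,6-trichlorobenzoyl chloride, Et3N, toluene, rt (mixed anhydride); then 6, 80 °C
Reagents that add atoms: angelic acid, C/C=C(/C)C(=O)O
Why: Yamaguchi-type esterification through the mixed anhydride without DMAP is the established way to transfer an angeloyl group without Z to E isomerisation, and the carbinol configuration is retained.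

Step 6
Reactants: 7 ring angelate
Product: 8 (1S,2R,3R,4S,6S)-3-acetoxy-4-(3-hydroxyprop-1-en-2-yl)-1-methyl-7-oxabicyclo[4.1.0]heptan-2-yl (Z)-2-methylbut-2-enoate
Conditions: SeO2 (cat.), t-BuOOH, CH2Cl2, rt
Reagents that add atoms: selenium dioxide, O=[Se]=O (transfers the oxygen); tert-butyl hydroperoxide, CC(C)(C)OO (terminal oxidant that supplies it)
Why: Selenium dioxide allylic oxidation (ene reaction, then [2,3]-sigmatropic shift) should attack the electron-rich 1,1-disubstituted alkene at its methyl group, because the ring methine is hindered and deactivated by the neighbouring acetoxy carbon and the angelate alkene is electron-poor.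

Step 7
Reactants: 8 allylic alcohol
Product: 9 (1S,2R,3R,4S,6S)-3-acetoxy-1-methyl-4-(3-oxoprop-1-en-2-yl)-7-oxabicyclo[4.1.0]heptan-2-yl (Z)-2-methylbut-2-enoate
Conditions: MnO2, CH2Cl2, rt
Reagents that add atoms: none
Why: MnO2 oxidises only the primary allylic alcohol, to the 2-substituted acrolein, under neutral conditions that spare the epoxide and the esters.

Step 8
Reactants: 10 3-hydroxy-3-methylbutan-2-one
Product: 11 3-methyl-3-(triethylsilyloxy)butan-2-one
Conditions: Et3SiOTf, 2,6-lutidine, CH2Cl2, −78 → 0 °C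
Reagents that add atoms: triethylsilyl trifluoromethanesulfonate, CC[Si](CC)(CC)OS(=O)(=O)C(F)(F)F
Why: Silylation of the tertiary alcohol with a silyl triflate masks the hydroxyl so that the chloroborane of step 9 meets only the ketone.

Step 9
Reactants: 9 enal; 11 silyloxy methyl ketone
Product: 14 (1S,2R,3R,4S,6S)-3-acetoxy-4-[(3R)-3-hydroxy-6-methyl-5-oxo-6-(triethylsilyloxy)hept-1-en-2-yl]-1-methyl-7-oxabicyclo[4.1.0]heptan-2-yl (Z)-2-methylbut-2-enoate, via enol borinate 12 (not isolated), via boron aldolate 13 (not isolated)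
Conditions: 11, (−)-Ipc2BCl, Et3N, Et2O, 0 °C; then 9, −78 → −20 °C; H2O2, pH 7 buffer, MeOH, 0 °C
Reagents that add atoms: none
Why: Amine-assisted enolisation of 11 by the chloroborane can occur only at the methyl group (the other α-carbon is the quaternary C(CH3)2O carbon), and the enol diisopinocampheylborinate 12 should add 1,2 to the non-enolisable α-branched enal 9 through a closed six-membered boron-bound transition state to give aldolate 13, which oxidative work-up releases as 14. The closest known reaction type is the diisopinocampheylboron-mediated asymmetric aldol reaction of methyl ketones with aldehydes, for which 2-substituted acroleins are among the best acceptors. No ring is closed. The one new stereocentre, C-3', is set by the isopinocampheyl ligands: the reagent from (+)-α-pinene directs the enolate to the re face of the formyl group, which corresponds to the (3'R)-carbinol, while the nearest ring stereocentre (C-4, β to the formyl carbon) is expected to exert only a weak bias. The step needs 1,2- over 1,4-addition and tolerance of the epoxide and three esters; the cyclic transition state secures the first, and pre-forming the enolate so that no free chloroborane remains, at low temperature, secures the second.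

Step 10
Reactants: 14 aldol adduct
Product: 15 (1S,2R,3R,4S,6S)-3-acetoxy-1-methyl-4-[(3R)-6-methyl-5-oxo-3,6-bis(triethylsilyloxy)hept-1-en-2-yl]-7-oxabicyclo[4.1.0]heptan-2-yl (Z)-2-methylbut-2-enoate
Conditions: Et3SiCl, imidazole, DMF, 0 °C → rt
Reagents that add atoms: chlorotriethylsilane, CC[Si](Cl)(CC)CC
Why: Silyl ether formation at the secondary allylic hydroxyl under mild base blocks O-3' so that it cannot be acylated in step 12.

Step 11
Reactants: 15 bis-silyl ketone
Product: 16 (1S,2R,3R,4S,6S)-3-acetoxy-4-[(3R,5R)-5-hydroxy-6-methyl-3,6-bis(triethylsilyloxy)hept-1-en-2-yl]-1-methyl-7-oxabicyclo[4.1.0]heptan-2-yl (Z)-2-methylbut-2-enoate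
Conditions: (S)-Me-CBS oxazaborolidine [(S)-1-methyl-3,3-diphenyltetrahydro-1H,3H-pyrrolo[1,2-c][1,3,2]oxazaborole], catecholborane, toluene, −78 → −40 °C; then MeOH, pH 7 buffer
Reagents that add atoms: none
Why: Corey–Bakshi–Shibata reduction, in which the ketone binds the catalyst with its large C(CH3)2OSiEt3 group turned away and the (S)-catalyst delivers hydride to the face that should give the (5'R)-alcohol (1,3-anti to C-3'), while catecholborane at low temperature leaves alkenes, esters and the epoxide alone.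

Step 12
Reactants: 16 secondary alcohol
Product: 17 (1S,2R,3R,4S,6S)-3-acetoxy-1-methyl-4-[(3R,5R)-6-methyl-5-{[(Z)-2-methylbut-2-enoyl]oxy}-3,6-bis(triethylsilyloxy)hept-1-en-2-yl]-7-oxabicyclo[4.1.0]heptan-2-yl (Z)-2-methylbut-2-enoate
Conditions: angelic acid, 2,4,6-trichlorobenzoyl chloride, Et3N, toluene, rt (mixed anhydride); then 16, 80 °C
Reagents that add atoms: angelic acid, C/C=C(/C)C(=O)O
Why: The same DMAP-free Yamaguchi-type esterification acylates the only free hydroxyl, hindered but secondary, with retention at C-5' and without Z to E isomerisation of either angelate.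

Step 13
Reactants: 17 bis-silyl ether
Product: 18 the target, (1S,2R,3R,4S,6S)-3-acetoxy-4-[(3R,5R)-3,6-dihydroxy-6-methyl-5-{[(Z)-2-methylbut-2-enoyl]oxy}hept-1-en-2-yl]-1-methyl-7-oxabicyclo[4.1.0]heptan-2-yl (Z)-2-methylbut-2-enoate
Conditions: HF·pyridine, pyridine, THF, 0 °C → rt
Reagents that add atoms: none
Why: Fluoride cleavage of both triethylsilyl ethers under buffered, weakly acidic conditions should avoid base-induced 1,3-migration of the C-5' angelate and opening of the epoxide, and touches no stereocentre.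

Compound list
1 | (R)-(−)-carvone, (5R)-2-methyl-5-(prop-1-en-2-yl)cyclohex-2-en-1-one | C=C(C)[C@@H]1CC=C(C)C(=O)C1 | starting material
2 | lithium (3R)-6-methyl-3-(prop-1-en-2-yl)cyclohexa-1,5-dien-1-olate (kinetic dienolate of 1, not isolated) | C=C(C)[C@@H]1CC=C(C)C([O-])=C1.[Li+] | intermediate
3 | (5S,6S)-6-hydroxy-2-methyl-5-(prop-1-en-2-yl)cyclohex-2-en-1-one | C=C(C)[C@@H]1CC=C(C)C(=O)[C@H]1O | intermediate
4 | (1R,6S)-3-methyl-2-oxo-6-(prop-1-en-2-yl)cyclohex-3-en-1-yl acetate | C=C(C)[C@@H]1CC=C(C)C(=O)[C@@H]1OC(C)=O | intermediate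
5 | (1R,2S,6S)-2-hydroxy-3-methyl-6-(prop-1-en-2-yl)cyclohex-3-en-1-yl acetate | C=C(C)[C@@H]1CC=C(C)[C@H](O)[C@@H]1OC(C)=O | intermediate
6 | (1R,2R,3R,4S,6S)-2-hydroxy-1-methyl-4-(prop-1-en-2-yl)-7-oxabicyclo[4.1.0]heptan-3-yl acetate | C=C(C)[C@@H]1C[C@@H]2O[C@]2(C)[C@H](O)[C@@H]1OC(C)=O | intermediate
7 | (1S,2R,3R,4S,6S)-3-acetoxy-1-methyl-4-(prop-1-en-2-yl)-7-oxabicyclo[4.1.0]heptan-2-yl (Z)-2-methylbut-2-enoate | C=C(C)[C@@H]1C[C@@H]2O[C@]2(C)[C@H](OC(=O)/C(C)=C\C)[C@@H]1OC(C)=O | intermediate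
8 | (1S,2R,3R,4S,6S)-3-acetoxy-4-(3-hydroxyprop-1-en-2-yl)-1-methyl-7-oxabicyclo[4.1.0]heptan-2-yl (Z)-2-methylbut-2-enoate | C=C(CO)[C@@H]1C[C@@H]2O[C@]2(C)[C@H](OC(=O)/C(C)=C\C)[C@@H]1OC(C)=O | intermediate
9 | (1S,2R,3R,4S,6S)-3-acetoxy-1-methyl-4-(3-oxoprop-1-en-2-yl)-7-oxabicyclo[4.1.0]heptan-2-yl (Z)-2-methylbut-2-enoate | C=C(C=O)[C@@H]1C[C@@H]2O[C@]2(C)[C@H](OC(=O)/C(C)=C\C)[C@@H]1OC(C)=O | intermediate
10 | 3-hydroxy-3-methylbutan-2-one | CC(=O)C(C)(C)O | starting material
11 | 3-methyl-3-(triethylsilyloxy)butan-2-one | CC(=O)C(C)(C)O[Si](CC)(CC)CC | intermediate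
12 | bis[(1R,2S,3R,5R)-2,6,6-trimethylbicyclo[3.1.1]heptan-3-yl]borinic acid 3-methyl-3-(triethylsilyloxy)but-1-en-2-yl ester (enol borinate, not isolated) | C=C(OB([C@@H]1C[C@@H]2C[C@@H](C2(C)C)[C@H]1C)[C@@H]1C[C@@H]2C[C@@H](C2(C)C)[C@H]1C)C(C)(C)O[Si](CC)(CC)CC | intermediate
13 | O-3' diisopinocampheylborinate of aldol 14 (boron aldolate, not isolated) | C=C([C@H](OB([C@@H]1C[C@@H]2C[C@@H](C2(C)C)[C@H]1C)[C@@H]1C[C@@H]2C[C@@H](C2(C)C)[C@H]1C)CC(=O)C(C)(C)O[Si](CC)(CC)CC)[C@@H]1C[C@@H]2O[C@]2(C)[C@H](OC(=O)/C(C)=C\C)[C@@H]1OC(C)=O | intermediate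
14 | (1S,2R,3R,4S,6S)-3-acetoxy-4-[(3R)-3-hydroxy-6-methyl-5-oxo-6-(triethylsilyloxy)hept-1-en-2-yl]-1-methyl-7-oxabicyclo[4.1.0]heptan-2-yl (Z)-2-methylbut-2-enoate | C=C([C@H](O)CC(=O)C(C)(C)O[Si](CC)(CC)CC)[C@@H]1C[C@@H]2O[C@]2(C)[C@H](OC(=O)/C(C)=C\C)[C@@H]1OC(C)=O | intermediate
15 | (1S,2R,3R,4S,6S)-3-acetoxy-1-methyl-4-[(3R)-6-methyl-5-oxo-3,6-bis(triethylsilyloxy)hept-1-en-2-yl]-7-oxabicyclo[4.1.0]heptan-2-yl (Z)-2-methylbut-2-enoate | C=C([C@H](O[Si](CC)(CC)CC)CC(=O)C(C)(C)O[Si](CC)(CC)CC)[C@@H]1C[C@@H]2O[C@]2(C)[C@H](OC(=O)/C(C)=C\C)[C@@H]1OC(C)=O | intermediate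
16 | (1S,2R,3R,4S,6S)-3-acetoxy-4-[(3R,5R)-5-hydroxy-6-methyl-3,6-bis(triethylsilyloxy)hept-1-en-2-yl]-1-methyl-7-oxabicyclo[4.1.0]heptan-2-yl (Z)-2-methylbut-2-enoate | C=C([C@H](O[Si](CC)(CC)CC)C[C@@H](O)C(C)(C)O[Si](CC)(CC)CC)[C@@H]1C[C@@H]2O[C@]2(C)[C@H](OC(=O)/C(C)=C\C)[C@@H]1OC(C)=O | intermediate
17 | (1S,2R,3R,4S,6S)-3-acetoxy-1-methyl-4-[(3R,5R)-6-methyl-5-{[(Z)-2-methylbut-2-enoyl]oxy}-3,6-bis(triethylsilyloxy)hept-1-en-2-yl]-7-oxabicyclo[4.1.0]heptan-2-yl (Z)-2-methylbut-2-enoate | C=C([C@H](O[Si](CC)(CC)CC)C[C@@H](OC(=O)/C(C)=C\C)C(C)(C)O[Si](CC)(CC)CC)[C@@H]1C[C@@H]2O[C@]2(C)[C@H](OC(=O)/C(C)=C\C)[C@@H]1OC(C)=O | intermediate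
18 | (1S,2R,3R,4S,6S)-3-acetoxy-4-[(3R,5R)-3,6-dihydroxy-6-methyl-5-{[(Z)-2-methylbut-2-enoyl]oxy}hept-1-en-2-yl]-1-methyl-7-oxabicyclo[4.1.0]heptan-2-yl (Z)-2-methylbut-2-enoate | C=C([C@H](O)C[C@@H](OC(=O)/C(C)=C\C)C(C)(C)O)[C@@H]1C[C@@H]2O[C@]2(C)[C@H](OC(=O)/C(C)=C\C)[C@@H]1OC(C)=O | target

Total step count: 13.
Longest linear sequence: 12 steps (steps 1–7 and 9–13, from (R)-carvone); step 8 is a one-step branch.

Steps most likely to fail

Step 5. The acetyl group may migrate from O-3 to the neighbouring cis O-2 hydroxyl during the slow, heated acylation, which would scramble the two esters. The fallback sets out from 6 and comes back at 7. The acetate is first removed (K2CO3, MeOH, 0 °C) to give the all-cis epoxy diol F1. Bu2SnO in refluxing toluene should convert it into the dibutylstannylene acetal F2, which is expected to react with the angelic mixed anhydride at room temperature at the equatorial O-2 to give the mono-angelate F3. Fast acetylation of the remaining axial O-3 hydroxyl (Ac2O, pyridine, DMAP, 0 °C) then gives 7. The slow acylation is thus run on a substrate that carries a single acyl group, and the acetate enters last.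

Step 6. The ene reaction may occur at the ring methine C-4 instead of the methyl group, the product may be over-oxidised, or selenious acid may open the epoxide. The fallback sets out from 7 and comes back at 9, by-passing 8. Ene-type allylic chlorination with hypochlorous acid (Ca(OCl)2, solid CO2, CH2Cl2–water, 0 °C) should give the allylic chloride F4 by proton loss from the methyl group. Ganem-type oxidation with N-methylmorpholine N-oxide in MeCN at 40 °C then converts it directly into enal 9.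

Step 12. The neopentyl-like C-5' hydroxyl may fail to acylate, or prolonged heating may erode the Z geometry. The fallback sets out from 16 and comes back at 17, and builds the angelate on the oxygen in two operations. Steglich acylation with 2-[bis(2,2,2-trifluoroethoxy)phosphoryl]propanoic acid (DCC, DMAP, CH2Cl2) should give the phosphonate ester F5; DMAP catalysis is allowed here because the acyl group holds no Z-alkene yet. Still–Gennari olefination (KN(SiMe3)2, 18-crown-6, THF, −78 °C, then acetaldehyde) then forms the (Z)-2-methylbut-2-enoate and so gives 17.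

Further compounds
F1 | step 5 | (1R,2R,3R,4S,6S)-1-methyl-4-(prop-1-en-2-yl)-7-oxabicyclo[4.1.0]heptane-2,3-diol | C=C(C)[C@@H]1C[C@@H]2O[C@]2(C)[C@H](O)[C@@H]1O
F2 | step 5 | 2,3-O-dibutylstannylene acetal of F1 | C=C(C)[C@@H]1C[C@@H]2O[C@]2(C)[C@@H]3O[Sn](CCCC)(CCCC)O[C@H]13
F3 | step 5 | (1S,2R,3R,4S,6S)-3-hydroxy-1-methyl-4-(prop-1-en-2-yl)-7-oxabicyclo[4.1.0]heptan-2-yl (Z)-2-methylbut-2-enoate | C=C(C)[C@@H]1C[C@@H]2O[C@]2(C)[C@H](OC(=O)/C(C)=C\C)[C@@H]1O
F4 | step 6 | (1S,2R,3R,4S,6S)-3-acetoxy-4-(3-chloroprop-1-en-2-yl)-1-methyl-7-oxabicyclo[4.1.0]heptan-2-yl (Z)-2-methylbut-2-enoate | C=C(CCl)[C@@H]1C[C@@H]2O[C@]2(C)[C@H](OC(=O)/C(C)=C\C)[C@@H]1OC(C)=O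
F5 | step 12 | O-5' 2-[bis(2,2,2-trifluoroethoxy)phosphoryl]propanoate of 16 | C=C([C@H](O[Si](CC)(CC)CC)C[C@@H](OC(=O)C(C)P(=O)(OCC(F)(F)F)OCC(F)(F)F)C(C)(C)O[Si](CC)(CC)CC)[C@@H]1C[C@@H]2O[C@]2(C)[C@H](OC(=O)/C(C)=C\C)[C@@H]1OC(C)=O
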